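L and Q kept one sum in the north-east run, 99.6% of the charge at 10.0 min, so I took the conversion x, read as Q, as the clock of each flask.

| setting | north-east | Thursday's | Wednesday's | Sunday's | Friday's | Saturday's |
|---|---|---|---|---|---|---|
| L | 5 mM | 5.0 mM | 5.0 mM | 5.0 mM | 5.0 mM | 5.0 mM |
| D | 0.098 µM | 0.12 µM | 0.80 µM | 0.50 µM | 0.15 µM | 0.25 µM |
| remark | run made earlier |  |  |  |  |  |
| time |  | 10 min | 10 min | 10 min | 10 min | 10 min |

north-east run (percent of the L charged)

| time / min | Q / % | L / % |
|---|---|---|
| 2.00 | 52.9 | 46.7 |
| 4.00 | 65.0 | 34.6 |
| 6.00 | 69.4 | 30.0 |
| 8.00 | 70.8 | 28.8 |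
| 10.0 | 72.1 | 27.5 |

(each reading ± 0.3 percentage points)

- the earlier runs were read with a standard deviation of 0.3 percentage points
- no earlier run changes the charge of D; that part of a forecast is a guess

1. all flasks from highest to lowest amount of Q, in percent of the L charged, at 10 min (Thursday's / Wednesday's / Sunday's / Friday's / Saturday's)
2. the amount of Q, in percent of the L charged of the flask you put first, at 10 min
3. the amount of Q, in percent of the L charged of the flask you put last, at 10 min

I supposed that D turns L over at a rate first order in [L] and is lost at a rate proportional to [D][Q]. Dividing the two rates removes time, so [D] + B·G stays at the charged [D], where G = ln(charged [L]/[L]) − x. B is the kill charge, the D lost per unit of G at this charge of L, which I took to be the same for each charge of D. A flask under this product inactivation stalls where G equals its charge of D divided by B.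

I read B in two ways. Taking the last reading as the stall gave 0.176 µM. Independently, the first-order constant of L loss stands for [D], and it was 0.150 min⁻¹ at G = 0.307, then 0.0713 min⁻¹ at G = 0.453. That line reaches zero at G = 0.586, which gives B = 0.167 µM, close to the first value. But the same line starts at 0.315 min⁻¹, while the first window ran at 0.381 min⁻¹, faster than the line allows. So I took the first-order law for the part that cheated: these readings asked for a rate per D that falls more steeply than [L].

My stalls followed the charge of D: 76.4% for Thursday's, which I trusted, and 99.6% for Wednesday's, which I read as too high. The forecast gave Wednesday's > Sunday's > Saturday's > Friday's > Thursday's, with top 99.4% and low 79%, on the ground that “Total turnover then scales with D”.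

The simulation gave Wednesday's > Sunday's > Saturday's > Friday's > Thursday's, with top 91.0% and low 74.5%.

    L + D → Q + D, rate k1*[L]^2.5*[D]/(1 + ([L]/Kh1)^2.5) (5.10 mM, k = 5.10 × 10⁸ M⁻²·⁵ s⁻¹)
    D + Q → E (k = 1.40 M⁻¹ s⁻¹)
    2 L → X (k = 0.00480 M⁻¹ s⁻¹)

In Wednesday's flask, L went to Q while D was still active: half of that step's turnover up to 10.0 min was done by 0.166 min and 95% by 2.00 min. D then fell to 17.6% of its charge at 5.00 min and 2.62% at 10.0 min, with L still at 8.89%. Reckoned from the D lost by 10.0 min, B came to 0.175 µM in Thursday's flask but 0.516 µM in Wednesday's. A neighbour, Wednesday's flask with 0.320 µM of D instead, reached 84.8% of Q by 10.0 min, which gives B = 0.293 µM.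

The earlier runs and the new flask stem from a simulated flask with made-up constants; the scatter is artificial.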